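The runs were generated by integration on assumed constants.

The trap I watched for was to count the held gas as a charge: the solution holds at most 25 mM, less than the 0.10 M of substrate in dusk, and at the start it holds none, so the question is how fast gas crosses over.

common to all: gas 25 mM (held)

| charge | substrate | remark | time |
|---|---|---|---|
| teal | 0.11 M | run made earlier |  |
| dusk | 0.10 M |  | 2.0 d |
| winter | 0.20 M |  | 2.0 d |
| spring | 0.40 M |  | 2.0 d |
| summer | 0.80 M |  | 2.0 d |
| autumn | 1.5 M |  | 2.0 d |

teal run (percent of the substrate charged)

| time / h | bis adduct / % | substrate / % |
|---|---|---|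
| 2.00 | 0.2 | 92.5 |
| 4.00 | 2.1 | 83.2 |
| 6.00 | 2.8 | 73.0 |
| 8.00 | 5.4 | 64.4 |
| 10.0 | 8.3 | 56.7 |

(scatter of a reading: 0.5 percentage points)

* [bis adduct] at the end for dusk, winter, spring, summer, autumn, in this order
* the shape of the row from first to last (rises, then falls / rises all the way / falls all the way / hardly changes / falls, then rises)

- what was read earlier has a scatter of 0.5 percentage points, one standard deviation
- at the start none of the gas is in solution
- "hardly changes" means that all values lie within two and a half points (for a concentration: within two and a half percent of the largest)

I wrote the balance of the dissolved gas, the limiting reagent, at concentration c: dc/dt = kLa(csat − c) − uptake, with kLa the transfer coefficient. Its ceiling is J = kLa·csat, the delivery into gas-free solution.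

I read the teal table column against column. Each substrate lost took one gas and each bis adduct one more, so between 4.00 h and 10.0 h the two columns give an uptake U = 0.00600 M h⁻¹. With c above zero, U is a floor for J.

The substrate column, from first row to last, falls at 0.0612 h⁻¹, and that line runs back to a lag of 0.726 h. In the balance, c relaxes at kLa plus the consumption term, so kLa lies below one over the lag, and J lies below 0.0345 M h⁻¹, which is more than U.

Over 2.0 d, the floor gives G = 0.288 M, the gas allowance: gas delivered in the time at teal's uptake. Divided by the charge, it gives 2.88 gas per substrate for dusk and 0.192 for autumn, while bis adduct takes two. So I expected a row that rises and then falls, turning between 0.144 M and 0.828 M of substrate.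

The forecast gave 0.076 M, 0.138 M, 0.221 M, 0.266 M and 0.236 M, shape rises, then falls, saying “bis concentration peaks near 0.8 M”.

The flask gave 0.0476 M, 0.0896 M, 0.113 M, 0.0942 M and 0.0643 M: rises, then falls.

    substrate + reagent → mono adduct (k = 5.10 L mol⁻¹ h⁻¹)
    reagent + mono adduct → bis adduct (k = 3.70 L mol⁻¹ h⁻¹)
    reagent + bis adduct → tris adduct (k = 1.30 L mol⁻¹ h⁻¹)
    gas ⇌ reagent, rate k4*(csat - [reagent]) (kL = 0.510 h⁻¹)
    bis adduct ⇌ isomer of the product (K = 1.40, k = 0.00340 h⁻¹)

The reagent here is the dissolved gas c. The row turned at 0.40 M, and spring ended with 41.8% mono adduct and 23.7% substrate. In autumn the allowance G stood for 0.192 gas per substrate. With one gas counted in mono adduct, two in bis adduct and in isomer of the product, and 3 in tris adduct, the products of autumn at the end held 0.380 gas per substrate charged, twice the allowance, with the reagent at 0.00175 M after 2.00 d.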